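**Retrosynthetic overview**
1. Target ⇐ late O-acylations (tertiary angelate, secondary acetate) ⇐ one-pot methylenation of a C1 aldehyde and a C4 methyl ketone, so vinyl and isopropenyl appear last.
2. Methyl ketone and free 8-OH ⇐ CH3Li opening of a temporary bridged δ-lactone (C4(=O)–O8 spanning C5 and C8); on this cage C5 is fixed, C6 is reduced, the γ-lactone (ring B, O6–C12) is closed and C11 is methylated, then hydroxylated.
3. 8-O ⇐ catalyst-controlled conjugate borylation/oxidation of a cyclohexenone (C6=O, C7=C8).
4. Ring A (C5–C10) ⇐ acyclic O-allyl enol ether of a β-keto ester in one operation: Claisen rearrangement (C5–C10, chirality transfer from an allylic carbinol stereocentre), then intramolecular aldol condensation (C7–C8); the enol ether ⇐ Mitsunobu union of a (Z)-allylic alcohol and a β-keto ester.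
5. Enabling feature: quaternary C10 bears a vinyl group and is bonded to C5, which is α to the oxygenated C6 (Claisen retron vinyl–C10–C5–C6=O), and the oxygens on C6 and C8 are 1,3 across C7 (aldol retron). Ring order: carbocycle A → temporary bridged δ-lactone → γ-lactone B → δ-lactone opened.

Key step: step 6

Remark: atoms are numbered as in elemanolides (C5 CH–isopropenyl, C6 CH–O, C7 ring fusion, C8 CH–OAc, C9 CH2, C10 quaternary, C11/C12 lactone carbons, C1/C2 vinyl, C4 isopropenyl carbon). The β-keto ester centre C5 is epimerisable until the bridged lactone is closed and is drawn without configuration up to that point.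
Remark: the zinc reagent and the malonate half-ester salt are taken as commercial.

Step 1
Reactants: 1 pent-3-yn-2-one
Product: 2 (2S)-pent-3-yn-2-ol
Conditions: RuCl[(S,S)-TsDPEN](p-cymene) (1 mol %), i-PrOH, 23 °C
Reagents that add atoms: none
Why: Noyori asymmetric transfer hydrogenation of an alkynyl methyl ketone, in which the chiral ruthenium hydride distinguishes the alkynyl from the methyl flank and should deliver hydride to one carbonyl face to set the carbinol carbon as S.

Step 2
Reactants: 2 (2S)-pent-3-yn-2-ol
Product: 3 (2S,3Z)-4-iodopent-3-en-2-ol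
Conditions: NaAlH2(OCH2CH2OCH3)2, THF, 0 → 23 °C; then I2, −78 °C
Reagents that add atoms: iodine, II
Why: Hydroxyl-directed trans-hydroalumination of the propargylic alcohol puts hydrogen on the carbinol-side carbon and aluminium on the distal carbon, and iodinolysis with retention should give the (Z)-vinyl iodide without touching the stereocentre.

Step 3
Reactants: 3 (2S,3Z)-4-iodopent-3-en-2-ol; 4 (1,3-dioxolan-2-ylmethyl)zinc bromide
Product: 5 (2S,3Z)-5-(1,3-dioxolan-2-yl)-4-methylpent-3-en-2-ol
Conditions: Pd(PPh3)4 (5 mol %), 4 (2.5 equiv), THF, 50 °C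
Reagents that add atoms: none
Why: Negishi cross-coupling of an alkenyl iodide with an alkylzinc halide proceeds with retention of alkene geometry, so the acetal-bearing carbon should end cis to the carbinol carbon (Z) while the stereocentre is not involved.

Step 4
Reactants: 6 4-tert-butoxy-4-oxobutanoic acid; 7 potassium 3-methoxy-3-oxopropanoate
Product: 9 6-tert-butyl 1-methyl 3-oxohexanedioate, via acyl imidazolide 8 (not isolated)
Conditions: 1,1′-carbonyldiimidazole, THF, 23 °C; then 7, MgCl2, THF, 23 → 40 °C; 1 M HCl
Reagents that add atoms: 1,1′-carbonyldiimidazole, O=C(n1ccnc1)n1ccnc1 (imidazolyl group of 8 only)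
Why: Masamune–Brooks chain extension, in which the acyl imidazolide C-acylates the magnesium enolate of the malonate half-ester and decarboxylation should give the β-keto ester, no stereocentre being formed.

Step 5
Reactants: 5 (2S,3Z)-5-(1,3-dioxolan-2-yl)-4-methylpent-3-en-2-ol; 9 6-tert-butyl 1-methyl 3-oxohexanedioate
Product: 10 6-tert-butyl 1-methyl (2E)-3-{[(2R,3Z)-5-(1,3-dioxolan-2-yl)-4-methylpent-3-en-2-yl]oxy}hex-2-enedioate
Conditions: PPh3, diisopropyl azodicarboxylate, toluene, 0 → 23 °C
Reagents that add atoms: none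
Why: Mitsunobu O-alkylation of the acidic β-keto ester enol should give the (E)-β-alkoxyacrylate by SN2 displacement at the secondary allylic carbon, which inverts it from S to R, SN2′ attack being disfavoured by the fully substituted alkene terminus.

Step 6
Reactants: 10 6-tert-butyl 1-methyl (2E)-3-{[(2R,3Z)-5-(1,3-dioxolan-2-yl)-4-methylpent-3-en-2-yl]oxy}hex-2-enedioate
Product: 13 methyl (2R)-5-(2-tert-butoxy-2-oxoethyl)-2-methyl-6-oxo-2-[(1E)-prop-1-en-1-yl]cyclohex-4-ene-1-carboxylate (C1 epimers), via Claisen keto ester 11 (not isolated), via keto aldehyde 12 (not isolated)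
Conditions: o-xylene, 140 °C; then TsOH·H2O (0.2 equiv), acetone/H2O (10:1), 50 °C
Reagents that add atoms: water, O (carbonyl oxygen of 12 only)
Why: Heating induces a concerted [3,3]-sigmatropic (Claisen) rearrangement of the allyl β-alkoxyacrylate through a chair transition state, in which C5 bonds to C10, the enol ether oxygen becomes the C6 ketone and the allylic C–O bond is traded for the (E)-propenyl double bond. The acid then unmasks the C8 aldehyde, and the C6 ketone, enolising towards C7, closes ring A by an intramolecular aldol addition (6-(enolendo)-exo-trig) whose dehydration to the conjugated enone makes the sequence irreversible. The closest known reaction types are the thermal Claisen rearrangement of O-allyl enol ethers of β-keto esters with 1,3-chirality transfer and the acid-mediated aldol cyclodehydration of 1,5-keto aldehydes, the closing stage of a Robinson annulation. The only stereocentre that has to be controlled, quaternary C10, is set by the (R)-configured carbinol carbon of the allyl unit: its methyl group sits equatorial in the chair, so C5 can reach only one face of the (Z)-alkene and the chirality is transferred to C10 (R) while the carbinol carbon becomes sp2. C5 is formed as an epimerisable β-keto ester centre and is deliberately left open until step 8, and no stereocentre remains at C7 or C8. The step needs bond formation at the substituted allyl terminus rather than a 1,3-shift and ring closure from C7 rather than C5: the pericyclic pathway secures the first, closure from C5 would give a four-membered ring, and the dioxolane keeps C8 inert until the rearrangement is over.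

Step 7
Reactants: 13 methyl (2R)-5-(2-tert-butoxy-2-oxoethyl)-2-methyl-6-oxo-2-[(1E)-prop-1-en-1-yl]cyclohex-4-ene-1-carboxylate
Product: 15 methyl (2R,4S,5R)-5-(2-tert-butoxy-2-oxoethyl)-4-hydroxy-2-methyl-6-oxo-2-[(1E)-prop-1-en-1-yl]cyclohexane-1-carboxylate (C1 epimers), via boronate 14 (not isolated)
Conditions: Cu(OH)2 (5 mol %), enantiopure C2-symmetric 6,6′-bis(1-hydroxy-2,2-dimethylpropyl)-2,2′-bipyridine (6 mol %), AcOH (6 mol %), B2pin2 (1.2 equiv), H2O, 5 °C; then NaBO3·4H2O, THF/H2O, 23 °C
Reagents that add atoms: bis(pinacolato)diboron, CC1(C)OB(OC1(C)C)B1OC(C)(C)C(C)(C)O1 (boron of 14 only); sodium perborate, [Na+].[O-]OB=O (oxygen on C8)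
Why: Copper-catalysed enantioselective conjugate borylation of the enone followed by stereoretentive C–B oxidation: because methyl and propenyl on C10 are similar in size the substrate has little facial bias of its own, so the chiral bipyridine–copper boryl species (the ligand antipode being the one that adds boron cis to the C10 methyl) should set C8, and protonation and equilibration of the α-carbon should leave the C7 side chain trans to the C8 oxygen.

Step 8
Reactants: 15 methyl (2R,4S,5R)-5-(2-tert-butoxy-2-oxoethyl)-4-hydroxy-2-methyl-6-oxo-2-[(1E)-prop-1-en-1-yl]cyclohexane-1-carboxylate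
Product: 16 tert-butyl 2-{8-methyl-3,5-dioxo-8-[(1E)-prop-1-en-1-yl]-2-oxabicyclo[2.2.2]octan-6-yl}acetate (bridged keto lactone; lactone C4(=O)–O8 across C5 and C8, C10 methyl syn to the lactone bridge, C7 side chain anti to it)
Conditions: [Bu2Sn(NCS)OSnBu2(OH)]2 (5 mol %), toluene, 90 °C, 5 Å molecular sieves
Reagents that add atoms: none
Why: Distannoxane-catalysed intramolecular transesterification (lactonisation) under neutral conditions: the β-keto ester centre C5 epimerises through its enol and only the epimer whose ester is cis to the 8-hydroxyl can close the 2-oxabicyclo[2.2.2]octane lactone, which should fix C5 cis to O8, while the tert-butyl ester cannot compete and the β-hydroxy ketone is not exposed to base.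

Step 9
Reactants: 16 bridged keto lactone
Product: 19 bis-lactone (γ-lactone O6–C12(=O)–C11H2–C7 cis-fused on the C6–C7 bridge of the 2-oxabicyclo[2.2.2]octan-3-one; O6 and C11 on the face of the C9–C10 bridge), via hydroxy lactone ester 17 (not isolated), via hydroxy acid 18 (not isolated)
Conditions: NaBH4, CeCl3·7H2O, MeOH, −40 °C; aqueous work-up; then CF3CO2H/CH2Cl2 (1:4), 0 → 23 °C
Reagents that add atoms: none
Why: Luche-type hydride reduction followed by acid-mediated tert-butyl ester cleavage and lactonisation: hydride should attack the C6 ketone from the face of the lactone bridge because the other face is screened by the propenyl group on C10, which places the 6-hydroxyl cis to the C7 side chain so that the freed acid closes the cis-fused γ-lactone.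

Step 10
Reactants: 19 bis-lactone
Product: 20 11-methyl bis-lactone (methyl on C11 cis to H7)
Conditions: LiN(i-Pr)2 (1.1 equiv), THF, −78 °C; then CH3I, −78 → −40 °C
Reagents that add atoms: iodomethane, CI
Why: Lactone enolate alkylation: C11 is the only enolisable position because C5 is a bridgehead, and the electrophile should enter on the convex face of the cis-fused γ-lactone, cis to H7.

Step 11
Reactants: 20 11-methyl bis-lactone
Product: 21 11-hydroxy-11-methyl bis-lactone (hydroxyl cis to H7; C11 as in the target)
Conditions: KN(SiMe3)2 (1.2 equiv), THF, −78 °C; then 3-phenyl-2-(phenylsulfonyl)oxaziridine, −78 °C; aq NH4Cl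
Reagents that add atoms: 3-phenyl-2-(phenylsulfonyl)oxaziridine, O=S(=O)(c1ccccc1)N1OC1c1ccccc1
Why: Davis enolate hydroxylation: the planar C11 enolate is again attacked on the convex face, so oxygen should end cis to H7 and the methyl group is turned to the concave face, which is the C11 configuration of the target.

Step 12
Reactants: 21 11-hydroxy-11-methyl bis-lactone
Product: 22 7-acetyl-3,4-dihydroxy-3,6-dimethyl-6-[(1E)-prop-1-en-1-yl]hexahydro-1-benzofuran-2(3H)-one (C5, C6, C7, C8, C10 and C11 as in the target; C4 methyl ketone, free 8-OH)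
Conditions: CH3Li (2.1 equiv), THF, −78 °C; AcOH quench at −78 °C
Reagents that add atoms: methyllithium, [Li]C
Why: Single addition of methyllithium to a lactone, which stops at the lithium hemiketalate at low temperature: after deprotonation of the 11-hydroxyl the strained bridged δ-lactone carbonyl (C4) should react in preference to the γ-lactone carbonyl, which is flanked by the quaternary alkoxide carbon, and the quench releases the C4 methyl ketone and the 8-hydroxyl without touching C5.

Step 13
Reactants: 22 methyl ketone diol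
Product: 23 7-acetyl-3-hydroxy-3,6-dimethyl-2-oxo-6-[(1E)-prop-1-en-1-yl]octahydro-1-benzofuran-4-yl acetate (stereocentres as in 22)
Conditions: Ac2O, pyridine, CH2Cl2, 0 → 23 °C
Reagents that add atoms: acetic anhydride, CC(=O)OC(C)=O
Why: Pyridine-mediated esterification of the secondary 8-hydroxyl, which is expected to be selective because the tertiary 11-hydroxyl does not react without a stronger acyl-transfer catalyst.

Step 14
Reactants: 23 acetate
Product: 24 7-acetyl-6-formyl-3-hydroxy-3,6-dimethyl-2-oxooctahydro-1-benzofuran-4-yl acetate (stereocentres as in 22; aldehyde on C10)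
Conditions: O3, CH2Cl2, −78 °C; then (CH3)2S, −78 → 23 °C
Reagents that add atoms: ozone, [O-][O+]=O
Why: Ozonolysis with reductive work-up cleaves the propenyl group, the only C=C bond present, to the non-enolisable aldehyde on C10, whose configuration is untouched.

Step 15
Reactants: 24 keto aldehyde acetate
Product: 25 (3S,3aR,4S,6R,7R,7aS)-6-ethenyl-3-hydroxy-3,6-dimethyl-2-oxo-7-(prop-1-en-2-yl)octahydro-1-benzofuran-4-yl acetate
Conditions: Zn, CH2Br2, TiCl4, THF/CH2Cl2, 0 → 23 °C
Reagents that add atoms: dibromomethane, BrCBr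
Why: Takai–Lombardo methylenation converts the aldehyde into the vinyl group and the methyl ketone into the isopropenyl group under non-basic conditions, so that the α-centre C5 should not epimerise and the acetate and lactone stay intact.

Step 16
Reactants: 25 tertiary alcohol
Product: 26 (3S,3aR,4S,6R,7R,7aS)-4-(acetyloxy)-6-ethenyl-3,6-dimethyl-2-oxo-7-(prop-1-en-2-yl)octahydro-1-benzofuran-3-yl (2Z)-2-methylbut-2-enoate (target)
Conditions: LiN(SiMe3)2 (1.1 equiv), THF, −78 °C; then angelic anhydride, −78 → 0 °C; 1 M HCl
Reagents that add atoms: angelic anhydride, C/C=C(/C)C(=O)OC(=O)/C(C)=C\C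
Why: O-acylation of the lithium alkoxide of the tertiary α-hydroxy lactone with angelic anhydride should give the angelate, the low temperature and the absence of nucleophilic amine catalysts guarding against Z-to-E isomerisation to the tiglate.

**Compound list**
1 | pent-3-yn-2-one | CC#CC(C)=O | starting material
2 | (2S)-pent-3-yn-2-ol | C[C@H](O)C#CC | intermediate
3 | (2S,3Z)-4-iodopent-3-en-2-ol | C[C@H](O)/C=C(/C)I | intermediate
4 | (1,3-dioxolan-2-ylmethyl)zinc bromide | Br[Zn]CC1OCCO1 | starting material
5 | (2S,3Z)-5-(1,3-dioxolan-2-yl)-4-methylpent-3-en-2-ol | C[C@H](O)/C=C(/C)CC1OCCO1 | intermediate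
6 | 4-tert-butoxy-4-oxobutanoic acid (mono-tert-butyl succinate) | CC(C)(C)OC(=O)CCC(=O)O | starting material
7 | potassium 3-methoxy-3-oxopropanoate (potassium methyl malonate) | [K+].[O-]C(=O)CC(=O)OC | starting material
8 | tert-butyl 4-(1H-imidazol-1-yl)-4-oxobutanoate (acyl imidazolide) | CC(C)(C)OC(=O)CCC(=O)n1ccnc1 | intermediate (not isolated)
9 | 6-tert-butyl 1-methyl 3-oxohexanedioate | COC(=O)CC(=O)CCC(=O)OC(C)(C)C | intermediate
10 | 6-tert-butyl 1-methyl (2E)-3-{[(2R,3Z)-5-(1,3-dioxolan-2-yl)-4-methylpent-3-en-2-yl]oxy}hex-2-enedioate | C[C@@H](O/C(CCC(=O)OC(C)(C)C)=C/C(=O)OC)/C=C(/C)CC1OCCO1 | intermediate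
11 | 6-tert-butyl 1-methyl 2-{(2R,3E)-2-[(1,3-dioxolan-2-yl)methyl]pent-3-en-2-yl}-3-oxohexanedioate (C2 epimers) | COC(=O)C(C(=O)CCC(=O)OC(C)(C)C)[C@@](C)(/C=C/C)CC1OCCO1 | intermediate (not isolated)
12 | 6-tert-butyl 1-methyl 2-[(3R,4E)-3-methyl-1-oxohex-4-en-3-yl]-3-oxohexanedioate (C2 epimers) | COC(=O)C(C(=O)CCC(=O)OC(C)(C)C)[C@@](C)(/C=C/C)CC=O | intermediate (not isolated)
13 | methyl (2R)-5-(2-tert-butoxy-2-oxoethyl)-2-methyl-6-oxo-2-[(1E)-prop-1-en-1-yl]cyclohex-4-ene-1-carboxylate (C1 epimers) | C/C=C/[C@@]1(C)CC=C(CC(=O)OC(C)(C)C)C(=O)C1C(=O)OC | intermediate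
14 | methyl 5-(2-tert-butoxy-2-oxoethyl)-2-methyl-6-oxo-2-[(1E)-prop-1-en-1-yl]-4-(4,4,5,5-tetramethyl-1,3,2-dioxaborolan-2-yl)cyclohexane-1-carboxylate (boron cis to the C10 methyl, side chain trans to boron; configured as 15) | C/C=C/[C@@]1(C)C[C@H](B2OC(C)(C)C(C)(C)O2)[C@@H](CC(=O)OC(C)(C)C)C(=O)C1C(=O)OC | intermediate (not isolated)
15 | methyl (2R,4S,5R)-5-(2-tert-butoxy-2-oxoethyl)-4-hydroxy-2-methyl-6-oxo-2-[(1E)-prop-1-en-1-yl]cyclohexane-1-carboxylate (C1 epimers) | C/C=C/[C@@]1(C)C[C@H](O)[C@@H](CC(=O)OC(C)(C)C)C(=O)C1C(=O)OC | intermediate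
16 | tert-butyl 2-{8-methyl-3,5-dioxo-8-[(1E)-prop-1-en-1-yl]-2-oxabicyclo[2.2.2]octan-6-yl}acetate (methyl syn to the lactone bridge, side chain anti to it) | C/C=C/[C@@]1(C)C[C@H]2[C@@H](CC(=O)OC(C)(C)C)C(=O)[C@@H]1C(=O)O2 | intermediate
17 | tert-butyl 2-{5-hydroxy-8-methyl-3-oxo-8-[(1E)-prop-1-en-1-yl]-2-oxabicyclo[2.2.2]octan-6-yl}acetate (hydroxyl cis to the side chain, both anti to the lactone bridge) | C/C=C/[C@@]1(C)C[C@H]2[C@@H](CC(=O)OC(C)(C)C)[C@@H](O)[C@@H]1C(=O)O2 | intermediate (not isolated)
18 | 2-{5-hydroxy-8-methyl-3-oxo-8-[(1E)-prop-1-en-1-yl]-2-oxabicyclo[2.2.2]octan-6-yl}acetic acid (configured as 17) | C/C=C/[C@@]1(C)C[C@H]2[C@@H](CC(=O)O)[C@@H](O)[C@@H]1C(=O)O2 | intermediate (not isolated)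
19 | bis-lactone: γ-lactone (O6–C12) cis-fused on the C6–C7 bridge of the bridged δ-lactone (C4(=O)–O8); C5, C6, C7, C8, C10 as in 26 | C/C=C/[C@@]1(C)C[C@H]2[C@@H]3[C@@H](OC(=O)C3)[C@@H]1C(=O)O2 | intermediate
20 | 11-methyl bis-lactone (C11 methyl cis to H7) | C/C=C/[C@@]1(C)C[C@H]2[C@@H]3[C@@H](OC(=O)[C@H]3C)[C@@H]1C(=O)O2 | intermediate
21 | 11-hydroxy-11-methyl bis-lactone (hydroxyl cis to H7; C11 as in 26) | C/C=C/[C@@]1(C)C[C@H]2[C@@H]3[C@@H](OC(=O)[C@@]3(C)O)[C@@H]1C(=O)O2 | intermediate
22 | 7-acetyl-3,4-dihydroxy-3,6-dimethyl-6-[(1E)-prop-1-en-1-yl]hexahydro-1-benzofuran-2(3H)-one (all six stereocentres arranged as in 26) | C/C=C/[C@@]1(C)C[C@H](O)[C@@H]2[C@@H](OC(=O)[C@@]2(C)O)[C@@H]1C(C)=O | intermediate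
23 | 7-acetyl-3-hydroxy-3,6-dimethyl-2-oxo-6-[(1E)-prop-1-en-1-yl]octahydro-1-benzofuran-4-yl acetate (stereocentres as in 26) | C/C=C/[C@@]1(C)C[C@H](OC(C)=O)[C@@H]2[C@@H](OC(=O)[C@@]2(C)O)[C@@H]1C(C)=O | intermediate
24 | 7-acetyl-6-formyl-3-hydroxy-3,6-dimethyl-2-oxooctahydro-1-benzofuran-4-yl acetate (stereocentres as in 26) | O=C[C@@]1(C)C[C@H](OC(C)=O)[C@@H]2[C@@H](OC(=O)[C@@]2(C)O)[C@@H]1C(C)=O | intermediate
25 | (3S,3aR,4S,6R,7R,7aS)-6-ethenyl-3-hydroxy-3,6-dimethyl-2-oxo-7-(prop-1-en-2-yl)octahydro-1-benzofuran-4-yl acetate | C=C[C@@]1(C)C[C@H](OC(C)=O)[C@@H]2[C@@H](OC(=O)[C@@]2(C)O)[C@@H]1C(=C)C | intermediate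
26 | (3S,3aR,4S,6R,7R,7aS)-4-(acetyloxy)-6-ethenyl-3,6-dimethyl-2-oxo-7-(prop-1-en-2-yl)octahydro-1-benzofuran-3-yl (2Z)-2-methylbut-2-enoate | C=C[C@@]1(C)C[C@H](OC(C)=O)[C@@H]2[C@@H](OC(=O)[C@@]2(C)OC(=O)/C(C)=C\C)[C@@H]1C(=C)C | target

**Step count**
Total steps: 16. Longest linear sequence: 15 steps (steps 1–3 and 5–16, from 1 to 26); step 4 is a one-step side branch.

**Steps most likely to fail, with fallbacks**

Step 8. Dehydration of the β-hydroxy ketone back to the enone, or reluctance of the strained bicyclic lactone to close, may outrun the tin-catalysed transesterification. The fallback sets out from 15 and activates a free acid instead of exchanging an ester: the methyl ester is hydrolysed enzymatically (pig liver esterase, pH 7.5 phosphate buffer/acetone, 23 °C) to the β-keto acid F2, which is closed cold with EDC·HCl and DMAP (0.1 equiv) in CH2Cl2 at 0 °C, the C5 epimers still interconverting through the enol, and the route is rejoined at 16.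

Step 12. Collapse of the hemiketalate followed by a second addition, or competing attack on the γ-lactone, may erode the single addition of methyllithium. The fallback sets out from 21 and goes through an amide that cannot over-add: the bridged lactone is opened with CH3NH(OCH3)·HCl and i-PrMgCl (THF, −20 °C) to the Weinreb amide F3, and CH3MgBr (THF, 0 °C) then gives the methyl ketone, rejoining the route at 22.

Step 7. Poor facial selectivity at C8, or slow catalyst turnover caused by the acidic β-keto ester, may spoil the conjugate borylation. The fallback sets out from 13 and brings in the C8 oxygen by epoxidation instead: catalyst-controlled nucleophilic epoxidation (9-amino-9-deoxy-epi-quinine bis(trifluoroacetate) 10 mol %, 50 % aq H2O2, dioxane, 30 °C) gives the 7,8-epoxy ketone F1 with oxygen cis to the C10 methyl, and reductive opening of the C7–O bond with SmI2 (THF/MeOH, −90 °C), followed by equilibration at C7, rejoins the route at 15.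

Further compounds
F1 | step 7 | methyl 5-(2-tert-butoxy-2-oxoethyl)-4,5-epoxy-2-methyl-6-oxo-2-[(1E)-prop-1-en-1-yl]cyclohexane-1-carboxylate (7,8-epoxy ketone, epoxide cis to the C10 methyl) | C/C=C/[C@@]1(C)C[C@@H]2O[C@]2(CC(=O)OC(C)(C)C)C(=O)C1C(=O)OC
F2 | step 8 | (2R,4S,5R)-5-(2-tert-butoxy-2-oxoethyl)-4-hydroxy-2-methyl-6-oxo-2-[(1E)-prop-1-en-1-yl]cyclohexane-1-carboxylic acid (C1 epimers) | C/C=C/[C@@]1(C)C[C@H](O)[C@@H](CC(=O)OC(C)(C)C)C(=O)C1C(=O)O
F3 | step 12 | 3,4-dihydroxy-N-methoxy-N,3,6-trimethyl-2-oxo-6-[(1E)-prop-1-en-1-yl]octahydro-1-benzofuran-7-carboxamide (stereocentres as in 22) | C/C=C/[C@@]1(C)C[C@H](O)[C@@H]2[C@@H](OC(=O)[C@@]2(C)O)[C@@H]1C(=O)N(C)OC
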